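**Plan**

- Retrosynthesis: (a) both pyran O–CH2 bonds (allylic Williamson closure); (b) both C=C bonds of the central diene (double Z-selective olefination of succinaldehyde, two-directional); (c) the chain bonds CH2–C(phosphonate) (Michael) and C(=O)–vinyl; (d) in the cyclopentane, the bond between the ring CH2 and the ring CH that carries the side chain, together with the carbinol C–O bond (as C–B), back to an open-chain enoate tosylate from (R)-lavandulol.
- Forward order: lavandulol → (E)-enoate with a 2-tosyloxyethyl arm → cyclopentane (step 5) → keto phosphonoacetate chain → dimerisation on succinaldehyde → both tetrahydropyrans in the last step.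
- Enabling feature: in each cyclopentane the CH that bears the pyran lies between the carbinol carbon and the pyran O–CH carbon (a 1,3-dioxygenated triad), so it is the α-carbon of a latent β-hydroxy ester. The ring CH2 beside it is the end of a two-carbon arm on the isopropenyl-bearing carbon, so a β-boryl ester enolate can close the ring by SN2.
- Stereochemistry: isopropenyl centre from (R)-lavandulol; carbinol centre from ligand-controlled conjugate borylation (C–B to C–OH with retention); neighbouring CH from allylic-strain-controlled enolate alkylation (trans); pyran C2 from hydroxyl-directed 1,3-syn reduction; both Z-alkenes from Still–Gennari olefination. The C2 symmetry lets both halves be joined and both pyrans be closed in the same operations.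

Key step: step 5

Remark: (R)-(−)-lavandulol is taken as the purchased single enantiomer; material of lower enantiomeric purity would first be upgraded by lipase-mediated acylation.

**Route**

Step 1
Reactants: 1 (R)-lavandulol
Product: 3 ethyl (2E,4S)-7-methyl-4-(prop-1-en-2-yl)octa-2,6-dienoate, via (R)-lavandulal 2 (not isolated)
Conditions: PhI(OAc)2, TEMPO (10 mol%), CH2Cl2, rt; then Ph3P=CHCO2Et, rt
Reagents that add atoms: ethyl (triphenylphosphoranylidene)acetate, CCOC(=O)C=P(c1ccccc1)(c1ccccc1)c1ccccc1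
Why: the non-basic nitroxyl oxidation gives the β,γ-unsaturated aldehyde and the stabilised ylide traps it at once in an E-selective Wittig olefination, so the α-stereocentre has little time to epimerise or move into conjugation.

Step 2
Reactants: 3 ethyl (2E,4S)-7-methyl-4-(prop-1-en-2-yl)octa-2,6-dienoate
Product: 5 ethyl (2E,4S)-5-methyl-4-(2-oxoethyl)hexa-2,5-dienoate, via epoxide 4 (not isolated)
Conditions: mCPBA (1.05 equiv), NaHCO3, CH2Cl2, −10 °C; then H5IO6, THF/Et2O, 0 °C
Reagents that add atoms: 3-chloroperoxybenzoic acid, OOC(=O)c1cccc(Cl)c1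
Why: Prilezhaev epoxidation should pick the most electron-rich (trisubstituted) alkene over the 1,1-disubstituted and the electron-poor ones, and periodic acid then cleaves the epoxide oxidatively to the aldehyde with loss of acetone.

Step 3
Reactants: 5 ethyl (2E,4S)-5-methyl-4-(2-oxoethyl)hexa-2,5-dienoate
Product: 6 ethyl (2E,4S)-4-(2-hydroxyethyl)-5-methylhexa-2,5-dienoate
Conditions: NaBH4 (0.5 equiv), EtOH, −20 °C; AcOH quench
Reagents that add atoms: none
Why: chemoselective borohydride reduction of the aldehyde beside the enoate, with low temperature and acidic quench to suppress oxa-Michael closure of the alkoxide.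

Step 4
Reactants: 6 ethyl (2E,4S)-4-(2-hydroxyethyl)-5-methylhexa-2,5-dienoate
Product: 7 ethyl (2E,4S)-5-methyl-4-[2-(tosyloxy)ethyl]hexa-2,5-dienoate
Conditions: TsCl, Et3N, DMAP (cat.), CH2Cl2, 0 °C
Reagents that add atoms: 4-toluenesulfonyl chloride, Cc1ccc(cc1)S(Cl)(=O)=O
Why: standard sulfonylation of a primary alcohol, a tosylate being chosen over an iodide because it should be inert to boryl copper species.

Step 5
Reactants: 7 ethyl (2E,4S)-5-methyl-4-[2-(tosyloxy)ethyl]hexa-2,5-dienoate
Product: 9 ethyl (1S,2S,3S)-3-(prop-1-en-2-yl)-2-(4,4,5,5-tetramethyl-1,3,2-dioxaborolan-2-yl)cyclopentane-1-carboxylate, via boron enolate 8 (not isolated)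
Conditions: CuCl (10 mol%), 2,3-bis(tert-butylmethylphosphino)quinoxaline (11 mol%, the enantiomer that delivers boron to the required face), NaOtBu (15 mol%), B2pin2 (1.2 equiv), THF, 0 °C to rt, no protic additive; then KOtBu (2.2 equiv), DMPU, −40 to 0 °C; NH4Cl work-up
Reagents that add atoms: bis(pinacolato)diboron, CC1(C)OB(OC1(C)C)B1OC(C)(C)C(C)(C)O1
Why: Proposed new method: a ligated boryl copper species (monovalent copper) adds across the enoate of 7 and the copper enolate is turned over by B2pin2 to the boron enolate 8, so that no stoichiometric base meets the base-sensitive skipped dienoate; tert-butoxide then takes boron off oxygen and the potassium enolate displaces the primary tosylate, which joins the enolate carbon to the CH2 carbon of the arm. The closest known reaction types are the copper-catalysed asymmetric β-borylation of enoates, its aldol-terminated borylative cyclisations, the copper-catalysed borylative cyclisation of alkenyl sulfonates and halides, and conjugate silylation followed by enolate alkylation. The cyclopentane closes in a 5-exo-tet mode with the enolate double bond outside the forming ring. The boron-bearing centre is set by the chiral bisphosphine, chosen so that boron ends up anti to the isopropenyl group in the zigzag drawing of the chain (cis on the later ring), with only a weak bias of the lavandulol-derived centre to be overridden. The ester-bearing centre is set by allylic 1,3-strain: the enolate reacts with the C–H of the boron-bearing carbon in its plane, the tether reaches over one face and the boryl group lies on the other, which places the ester trans to boron, also the more stable arrangement, so that epimerisation can only help. The step needs conjugate borylation to outrun attack on the sulfonate and γ-deprotonation, and C- to outrun O-alkylation; a tosylate in place of an iodide, a base-free first stage and the five- against seven-membered transition state should secure these.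

Step 6
Reactants: 9 ethyl (1S,2S,3S)-3-(prop-1-en-2-yl)-2-(4,4,5,5-tetramethyl-1,3,2-dioxaborolan-2-yl)cyclopentane-1-carboxylate
Product: 10 ethyl (1S,2S,3R)-2-hydroxy-3-(prop-1-en-2-yl)cyclopentane-1-carboxylate
Conditions: NaBO3·4H2O, THF/H2O (1:1), rt
Reagents that add atoms: sodium perborate tetrahydrate, [Na+].[Na+].O[B-]1(O)OO[B-](O)(O)OO1
Why: perborate oxidation of the C–B bond proceeds by 1,2-migration with retention, so the hydroxyl takes the place of boron cis to the isopropenyl group while the alkene and ester stay untouched.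

Step 7
Reactants: 10 ethyl (1S,2S,3R)-2-hydroxy-3-(prop-1-en-2-yl)cyclopentane-1-carboxylate
Product: 11 (1S,2S,3R)-2-hydroxy-N-methoxy-N-methyl-3-(prop-1-en-2-yl)cyclopentane-1-carboxamide
Conditions: MeNH(OMe)·HCl, iPrMgCl, THF, −20 to 0 °C
Reagents that add atoms: N,O-dimethylhydroxylamine hydrochloride, CNOC.Cl
Why: aminolysis of the ester by the chloromagnesium amide gives the Weinreb amide, and the trans arrangement is the thermodynamic one so the α-centre is not at risk.

Step 8
Reactants: 11 (1S,2S,3R)-2-hydroxy-N-methoxy-N-methyl-3-(prop-1-en-2-yl)cyclopentane-1-carboxamide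
Product: 12 1-[(1S,2S,3R)-2-hydroxy-3-(prop-1-en-2-yl)cyclopentyl]prop-2-en-1-one
Conditions: CH2=CHMgBr (3.5 equiv), THF, −78 to −20 °C; inverse quench into cold aqueous NaHSO4
Reagents that add atoms: vinylmagnesium bromide, C=C[Mg]Br
Why: Weinreb ketone synthesis, in which the chelated tetrahedral adduct stops at the ketone stage and the inverse acidic quench keeps the released amine from adding to the enone.

Step 9
Reactants: 12 1-[(1S,2S,3R)-2-hydroxy-3-(prop-1-en-2-yl)cyclopentyl]prop-2-en-1-one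
Product: 13 methyl 2-[bis(2,2,2-trifluoroethoxy)phosphoryl]-5-[(1S,2S,3R)-2-hydroxy-3-(prop-1-en-2-yl)cyclopentyl]-5-oxopentanoate (both epimers at C2)
Conditions: (CF3CH2O)2P(O)CH2CO2Me (1.5 equiv), Cs2CO3 (0.1 equiv), MeCN, 0 °C
Reagents that add atoms: methyl bis(2,2,2-trifluoroethyl)phosphonoacetate, COC(=O)CP(=O)(OCC(F)(F)F)OCC(F)(F)F
Why: base-catalysed Michael addition of the acidic phosphonoacetate to the unhindered vinyl ketone, the new phosphonate-bearing centre being left as a mixture because it becomes sp2 in step 13.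

Step 10
Reactants: 13 methyl 2-[bis(2,2,2-trifluoroethoxy)phosphoryl]-5-[(1S,2S,3R)-2-hydroxy-3-(prop-1-en-2-yl)cyclopentyl]-5-oxopentanoate
Product: 14 methyl (5R)-2-[bis(2,2,2-trifluoroethoxy)phosphoryl]-5-hydroxy-5-[(1R,2S,3R)-2-hydroxy-3-(prop-1-en-2-yl)cyclopentyl]pentanoate
Conditions: Et2BOMe, THF/MeOH (4:1), −78 °C; NaBH4, −78 °C; AcOH, then MeOH azeotrope
Reagents that add atoms: none
Why: Narasaka–Prasad reduction, in which external hydride attacks the diethylboron chelate of the β-hydroxy ketone axially to give the 1,3-syn diol and so sets the carbinol centre that becomes C2 of the tetrahydropyran.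

Step 11
Reactants: 14 methyl (5R)-2-[bis(2,2,2-trifluoroethoxy)phosphoryl]-5-hydroxy-5-[(1R,2S,3R)-2-hydroxy-3-(prop-1-en-2-yl)cyclopentyl]pentanoate
Product: 15 methyl (5R)-5-acetoxy-5-[(1R,2S,3R)-2-acetoxy-3-(prop-1-en-2-yl)cyclopentyl]-2-[bis(2,2,2-trifluoroethoxy)phosphoryl]pentanoate
Conditions: Ac2O, pyridine, DMAP (cat.), CH2Cl2, 0 °C to rt
Reagents that add atoms: acetic anhydride, CC(=O)OC(C)=O
Why: acetylation masks both alcohols as groups that survive the basic olefination, fall off in the hydride reduction of step 14 and prevent δ-lactonisation onto the phosphonoacetate ester.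

Step 12
Reactants: 16 2,5-dimethoxytetrahydrofuran
Product: 17 succinaldehyde
Conditions: H2O, 90 °C; MeOH and H2O distilled off, toluene azeotrope; used at once
Reagents that add atoms: water, O
Why: hydrolysis of the cyclic bis-acetal liberates the dialdehyde, which is used fresh to avoid oligomerisation.

Step 13
Reactants: 15 methyl (5R)-5-acetoxy-5-[(1R,2S,3R)-2-acetoxy-3-(prop-1-en-2-yl)cyclopentyl]-2-[bis(2,2,2-trifluoroethoxy)phosphoryl]pentanoate (2.2 equiv); 17 succinaldehyde (1 equiv)
Product: 18 dimethyl (2Z,6Z)-2,7-bis{(3R)-3-acetoxy-3-[(1R,2S,3R)-2-acetoxy-3-(prop-1-en-2-yl)cyclopentyl]propyl}octa-2,6-dienedioate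
Conditions: KN(SiMe3)2, 18-crown-6, THF, −78 °C; then 17, −78 °C
Reagents that add atoms: none
Why: two-directional Still–Gennari variant of the Horner–Wadsworth–Emmons reaction, in which the bis(trifluoroethyl) phosphonate under dissociating conditions should give the (Z)-trisubstituted enoate (ester cis to the new chain) at both ends of the four-carbon dialdehyde.

Step 14
Reactants: 18 dimethyl (2Z,6Z)-2,7-bis{(3R)-3-acetoxy-3-[(1R,2S,3R)-2-acetoxy-3-(prop-1-en-2-yl)cyclopentyl]propyl}octa-2,6-dienedioate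
Product: 19 (1R,4Z,8Z,12R)-4,9-bis(hydroxymethyl)-1,12-bis[(1R,2S,3R)-2-hydroxy-3-(prop-1-en-2-yl)cyclopentyl]dodeca-4,8-diene-1,12-diol
Conditions: iBu2AlH (excess), CH2Cl2, −78 to 0 °C; aqueous potassium sodium tartrate
Reagents that add atoms: none
Why: diisobutylaluminium hydride reduces both enoates 1,2 to the allylic alcohols without touching the alkene geometry and cleaves the four acetates in the same operation.

Step 15
Reactants: 19 (1R,4Z,8Z,12R)-4,9-bis(hydroxymethyl)-1,12-bis[(1R,2S,3R)-2-hydroxy-3-(prop-1-en-2-yl)cyclopentyl]dodeca-4,8-diene-1,12-diol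
Product: 20 (1R,4Z,8Z,12R)-4,9-bis(chloromethyl)-1,12-bis[(1R,2S,3R)-2-hydroxy-3-(prop-1-en-2-yl)cyclopentyl]dodeca-4,8-diene-1,12-diol
Conditions: NCS (2.4 equiv), Me2S (2.8 equiv), CH2Cl2, −20 °C; then 19, −20 to 0 °C
Reagents that add atoms: N-chlorosuccinimide, O=C1CCC(=O)N1Cl
Why: Corey–Kim chlorination converts allylic alcohols into allylic chlorides by SN2 collapse of the alkoxysulfonium chloride without allylic transposition, while saturated secondary alcohols are returned unchanged in the absence of amine base.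

Step 16
Reactants: 20 (1R,4Z,8Z,12R)-4,9-bis(chloromethyl)-1,12-bis[(1R,2S,3R)-2-hydroxy-3-(prop-1-en-2-yl)cyclopentyl]dodeca-4,8-diene-1,12-diol
Product: 21 testudinariol A
Conditions: NaH (6 equiv), THF, 0 °C to rt
Reagents that add atoms: none
Why: double intramolecular Williamson etherification, in which each alkoxide at the carbinol next to the cyclopentane displaces the allylic chloride in a 6-exo-tet closure (the ring hydroxyl would need an eight-membered ring), with retention at the carbinol and of the Z-alkene.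

**Compound list**

1 | (R)-lavandulol, (2R)-5-methyl-2-(prop-1-en-2-yl)hex-4-en-1-ol | C=C(C)[C@H](CO)CC=C(C)C | starting material
2 | (R)-lavandulal, (2R)-5-methyl-2-(prop-1-en-2-yl)hex-4-enal | C=C(C)[C@H](C=O)CC=C(C)C | intermediate
3 | ethyl (2E,4S)-7-methyl-4-(prop-1-en-2-yl)octa-2,6-dienoate | C=C(C)[C@H](/C=C/C(=O)OCC)CC=C(C)C | intermediate
4 | ethyl (2E,4S)-4-[(3,3-dimethyloxiran-2-yl)methyl]-5-methylhexa-2,5-dienoate (both epoxide epimers) | C=C(C)[C@H](/C=C/C(=O)OCC)CC1OC1(C)C | intermediate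
5 | ethyl (2E,4S)-5-methyl-4-(2-oxoethyl)hexa-2,5-dienoate | C=C(C)[C@H](/C=C/C(=O)OCC)CC=O | intermediate
6 | ethyl (2E,4S)-4-(2-hydroxyethyl)-5-methylhexa-2,5-dienoate | C=C(C)[C@H](/C=C/C(=O)OCC)CCO | intermediate
7 | ethyl (2E,4S)-5-methyl-4-[2-(tosyloxy)ethyl]hexa-2,5-dienoate | C=C(C)[C@H](/C=C/C(=O)OCC)CCOS(=O)(=O)c1ccc(C)cc1 | intermediate
8 | boron enolate, 2-({(3S,4S)-1-ethoxy-5-methyl-3-(4,4,5,5-tetramethyl-1,3,2-dioxaborolan-2-yl)-4-[2-(tosyloxy)ethyl]hexa-1,5-dien-1-yl}oxy)-4,4,5,5-tetramethyl-1,3,2-dioxaborolane (enolate geometry open) | C=C(C)[C@H]([C@@H](C=C(OCC)OB1OC(C)(C)C(C)(C)O1)B2OC(C)(C)C(C)(C)O2)CCOS(=O)(=O)c3ccc(C)cc3 | intermediate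
9 | ethyl (1S,2S,3S)-3-(prop-1-en-2-yl)-2-(4,4,5,5-tetramethyl-1,3,2-dioxaborolan-2-yl)cyclopentane-1-carboxylate (boron cis to isopropenyl, ester trans to boron) | C=C(C)[C@H]1CC[C@H](C(=O)OCC)[C@H]1B2OC(C)(C)C(C)(C)O2 | intermediate
10 | ethyl (1S,2S,3R)-2-hydroxy-3-(prop-1-en-2-yl)cyclopentane-1-carboxylate | C=C(C)[C@H]1CC[C@H](C(=O)OCC)[C@H]1O | intermediate
11 | (1S,2S,3R)-2-hydroxy-N-methoxy-N-methyl-3-(prop-1-en-2-yl)cyclopentane-1-carboxamide | C=C(C)[C@H]1CC[C@H](C(=O)N(C)OC)[C@H]1O | intermediate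
12 | 1-[(1S,2S,3R)-2-hydroxy-3-(prop-1-en-2-yl)cyclopentyl]prop-2-en-1-one | C=C(C)[C@H]1CC[C@H](C(=O)C=C)[C@H]1O | intermediate
13 | methyl 2-[bis(2,2,2-trifluoroethoxy)phosphoryl]-5-[(1S,2S,3R)-2-hydroxy-3-(prop-1-en-2-yl)cyclopentyl]-5-oxopentanoate (both C2 epimers) | C=C(C)[C@H]1CC[C@H](C(=O)CCC(C(=O)OC)P(=O)(OCC(F)(F)F)OCC(F)(F)F)[C@H]1O | intermediate
14 | methyl (5R)-2-[bis(2,2,2-trifluoroethoxy)phosphoryl]-5-hydroxy-5-[(1R,2S,3R)-2-hydroxy-3-(prop-1-en-2-yl)cyclopentyl]pentanoate (1,3-syn diol, both C2 epimers) | C=C(C)[C@H]1CC[C@H]([C@H](O)CCC(C(=O)OC)P(=O)(OCC(F)(F)F)OCC(F)(F)F)[C@H]1O | intermediate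
15 | methyl (5R)-5-acetoxy-5-[(1R,2S,3R)-2-acetoxy-3-(prop-1-en-2-yl)cyclopentyl]-2-[bis(2,2,2-trifluoroethoxy)phosphoryl]pentanoate | C=C(C)[C@H]1CC[C@H]([C@H](OC(C)=O)CCC(C(=O)OC)P(=O)(OCC(F)(F)F)OCC(F)(F)F)[C@H]1OC(C)=O | intermediate
16 | 2,5-dimethoxytetrahydrofuran (cis/trans mixture) | COC1CCC(OC)O1 | starting material
17 | succinaldehyde (butanedial) | O=CCCC=O | intermediate
18 | dimethyl (2Z,6Z)-2,7-bis{(3R)-3-acetoxy-3-[(1R,2S,3R)-2-acetoxy-3-(prop-1-en-2-yl)cyclopentyl]propyl}octa-2,6-dienedioate | C=C(C)[C@H]1CC[C@H]([C@H](OC(C)=O)CC/C(=C/CC/C=C(/CC[C@H]([C@H]2CC[C@H](C(=C)C)[C@@H]2OC(C)=O)OC(C)=O)C(=O)OC)C(=O)OC)[C@H]1OC(C)=O | intermediate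
19 | (1R,4Z,8Z,12R)-4,9-bis(hydroxymethyl)-1,12-bis[(1R,2S,3R)-2-hydroxy-3-(prop-1-en-2-yl)cyclopentyl]dodeca-4,8-diene-1,12-diol | C=C(C)[C@H]1CC[C@H]([C@H](O)CC/C(=C/CC/C=C(/CC[C@H]([C@H]2CC[C@H](C(=C)C)[C@@H]2O)O)CO)CO)[C@H]1O | intermediate
20 | (1R,4Z,8Z,12R)-4,9-bis(chloromethyl)-1,12-bis[(1R,2S,3R)-2-hydroxy-3-(prop-1-en-2-yl)cyclopentyl]dodeca-4,8-diene-1,12-diol | C=C(C)[C@H]1CC[C@H]([C@H](O)CC/C(=C/CC/C=C(/CC[C@H]([C@H]2CC[C@H](C(=C)C)[C@@H]2O)O)CCl)CCl)[C@H]1O | intermediate
21 | testudinariol A (C2-symmetric; two 2-substituted 5-(Z)-alkylidene tetrahydropyrans joined through =CH–CH2–CH2–CH=, each carrying a 2-hydroxy-3-isopropenylcyclopentyl group) | C=C(C)[C@H]1CC[C@H]([C@H]2CC/C(=C/CC/C=C3/CC[C@H]([C@H]4CC[C@H](C(=C)C)[C@@H]4O)OC3)CO2)[C@H]1O | target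

**Step count and risks**

Total: 16 steps. Longest linear sequence: 15 steps (steps 1–11 and 13–16, from (R)-lavandulol); step 12 is a one-step side branch.

Steps most likely to fail:

1. Step 5 (proposed cascade). The boron enolate may not turn the catalyst over or may not be released cleanly by alkoxide, so that protonation or attack on the sulfonate competes with ring closure, and boron delivery next to the existing centre may show poor facial selectivity. Fallback with known chemistry, from 7 to 10: copper-catalysed asymmetric β-borylation of 7 under the usual protic conditions (CuCl, chiral bisphosphine, NaOtBu cat., B2pin2, MeOH, THF) should give the open-chain boronate ethyl (3R,4S)-5-methyl-3-(4,4,5,5-tetramethyl-1,3,2-dioxaborolan-2-yl)-4-[2-(tosyloxy)ethyl]hex-5-enoate F1. Buffered oxidation with NaBO3·4H2O should give ethyl (3R,4R)-3-hydroxy-5-methyl-4-[2-(tosyloxy)ethyl]hex-5-enoate F2, which is silylated at once (TBSOTf, 2,6-lutidine) to ethyl (3R,4R)-3-[(tert-butyldimethylsilyl)oxy]-5-methyl-4-[2-(tosyloxy)ethyl]hex-5-enoate F3. Intramolecular ester enolate alkylation (KN(SiMe3)2, THF/DMPU, −78 to −40 °C; same allylic-strain control) should close the ring to ethyl (1S,2S,3R)-2-[(tert-butyldimethylsilyl)oxy]-3-(prop-1-en-2-yl)cyclopentane-1-carboxylate F4, and Bu4NF returns to 10.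

2. Step 13. Z-selectivity may be lost at one of the two alkenes, and the dialdehyde may self-condense under base. Fallback, from 15 to 18, one-directional with isomer removal after each olefination: Still–Gennari olefination of 15 with 4,4-dimethoxybutanal should give methyl (2Z)-2-{(3R)-3-acetoxy-3-[(1R,2S,3R)-2-acetoxy-3-(prop-1-en-2-yl)cyclopentyl]propyl}-6,6-dimethoxyhex-2-enoate F5, purified as the single Z isomer. Mild aqueous acid should unmask methyl (2Z)-2-{(3R)-3-acetoxy-3-[(1R,2S,3R)-2-acetoxy-3-(prop-1-en-2-yl)cyclopentyl]propyl}-6-oxohex-2-enoate F6. A second Still–Gennari olefination of F6 with another equivalent of 15 returns to 18.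

3. Step 10. Facial selectivity may be poor if the boron chelate, which must span trans positions on the cyclopentane, forms incompletely, and the δ-hydroxy ester may lactonise on work-up. Fallback, from 13 to 14, with reagent control in place of chelation: silylation of the ring hydroxyl (Et3SiCl, imidazole) should give methyl 2-[bis(2,2,2-trifluoroethoxy)phosphoryl]-5-oxo-5-[(1S,2S,3R)-3-(prop-1-en-2-yl)-2-(triethylsilyloxy)cyclopentyl]pentanoate F7. Corey–Bakshi–Shibata reduction (BH3·SMe2 with the enantiomer of tetrahydro-1-methyl-3,3-diphenyl-1H,3H-pyrrolo[1,2-c][1,3,2]oxazaborole that delivers hydride to the required face) should give methyl (5R)-2-[bis(2,2,2-trifluoroethoxy)phosphoryl]-5-hydroxy-5-[(1R,2S,3R)-3-(prop-1-en-2-yl)-2-(triethylsilyloxy)cyclopentyl]pentanoate F8. HF·pyridine returns to 14.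

**Further compounds**

F1 | step 5 | ethyl (3R,4S)-5-methyl-3-(4,4,5,5-tetramethyl-1,3,2-dioxaborolan-2-yl)-4-[2-(tosyloxy)ethyl]hex-5-enoate | C=C(C)[C@H]([C@@H](CC(=O)OCC)B1OC(C)(C)C(C)(C)O1)CCOS(=O)(=O)c2ccc(C)cc2
F2 | step 5 | ethyl (3R,4R)-3-hydroxy-5-methyl-4-[2-(tosyloxy)ethyl]hex-5-enoate | C=C(C)[C@H]([C@@H](CC(=O)OCC)O)CCOS(=O)(=O)c1ccc(C)cc1
F3 | step 5 | ethyl (3R,4R)-3-[(tert-butyldimethylsilyl)oxy]-5-methyl-4-[2-(tosyloxy)ethyl]hex-5-enoate | C=C(C)[C@H]([C@@H](CC(=O)OCC)O[Si](C)(C)C(C)(C)C)CCOS(=O)(=O)c1ccc(C)cc1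
F4 | step 5 | ethyl (1S,2S,3R)-2-[(tert-butyldimethylsilyl)oxy]-3-(prop-1-en-2-yl)cyclopentane-1-carboxylate | C=C(C)[C@H]1CC[C@H](C(=O)OCC)[C@H]1O[Si](C)(C)C(C)(C)C
F5 | step 13 | methyl (2Z)-2-{(3R)-3-acetoxy-3-[(1R,2S,3R)-2-acetoxy-3-(prop-1-en-2-yl)cyclopentyl]propyl}-6,6-dimethoxyhex-2-enoate | C=C(C)[C@H]1CC[C@H]([C@H](OC(C)=O)CC/C(=C/CCC(OC)OC)C(=O)OC)[C@H]1OC(C)=O
F6 | step 13 | methyl (2Z)-2-{(3R)-3-acetoxy-3-[(1R,2S,3R)-2-acetoxy-3-(prop-1-en-2-yl)cyclopentyl]propyl}-6-oxohex-2-enoate | C=C(C)[C@H]1CC[C@H]([C@H](OC(C)=O)CC/C(=C/CCC=O)C(=O)OC)[C@H]1OC(C)=O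
F7 | step 10 | methyl 2-[bis(2,2,2-trifluoroethoxy)phosphoryl]-5-oxo-5-[(1S,2S,3R)-3-(prop-1-en-2-yl)-2-(triethylsilyloxy)cyclopentyl]pentanoate | C=C(C)[C@H]1CC[C@H](C(=O)CCC(C(=O)OC)P(=O)(OCC(F)(F)F)OCC(F)(F)F)[C@H]1O[Si](CC)(CC)CC
F8 | step 10 | methyl (5R)-2-[bis(2,2,2-trifluoroethoxy)phosphoryl]-5-hydroxy-5-[(1R,2S,3R)-3-(prop-1-en-2-yl)-2-(triethylsilyloxy)cyclopentyl]pentanoate | C=C(C)[C@H]1CC[C@H]([C@H](O)CCC(C(=O)OC)P(=O)(OCC(F)(F)F)OCC(F)(F)F)[C@H]1O[Si](CC)(CC)CC
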